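The constants used here were set for the occasion, and the outcome is calculated.

Pairing holds the ring back.

common to all: starting material 0.028 M; time 6.0 min

| run | temperature |
|---|---|
| alder | 20 °C |
| elm | 35 °C |

- which of these there is most of at the end, counted by the starting material in it, alder (side product / ring / starting material / open dimer)
- which of these there is most of at the end, counted by the starting material in it, elm (side product / ring / starting material / open dimer)
- amount of the one of these that there is most of at the end, in percent of the starting material charged, alder
- amount of the one of these that there is most of at the end, in percent of the starting material charged, elm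

- percent here means starting material units held: one open dimer or side product counts as two
- what is said of ring includes crystals
- a doubled species enters its step squared and goes two at a time
- crystals is a solid; its amount is given per volume of the solution
- the constants hold at 20 °C; other temperatures follow from the activation energies and enthalpies

    starting material → ring (k1 = 0.022 s⁻¹, Ea1 = 90.0 kJ mol⁻¹)
    starting material + starting material ⇌ open dimer (K2 = 450 L mol⁻¹, k2 = 12 L mol⁻¹ s⁻¹, Ea2 = 41.0 kJ mol⁻¹, ΔH2 = −51.0 kJ mol⁻¹)
    crystals ⇌ ring, rate k3*(cs3 - [ring]) while solid is left; crystals form when [ring] > cs3 (cs3 = 0.46 mM, k3 = 2.2 s⁻¹)
    starting material + ring → side product (k4 = 1.6 L mol⁻¹ s⁻¹, Ea4 = 35.0 kJ mol⁻¹)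
    (constants at 20 °C)

Starting material closes to ring with rate constant k = 0.022 s⁻¹ and pairs to open dimer with equilibrium constant K = 450 L mol⁻¹. At the start of alder, closing uses 0.033 of what pairing uses, so I let pairing come first and put the free level at B, a share 18.0 % of the charge.

Alder has two extremes. With no dimer, free starting material falls one power of ten every 1.74 min, which leaves 0.0363 % at 6.0 min. With a dimer that forms and never opens, free starting material keeps splitting between closing and pairing, and ring gets the share 11.3 %. The real flask lies between, since the dimer opens as free starting material goes. For free level F, the pool F + 2KF² loses kF, which integrates, side product apart, to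

k·t = ln(B/F) + N·(B − F)/B, with N = 4KB = 9.09

The first term is the logarithmic fall. The second adds the drain time, N/k = 6.89 min, the delay that the open dimer, here the resting state, puts on that fall.

Alder stops at 6.0 min, short of its drain time. Trying F = B/4 gives t = 6.21 min, close enough. That means free starting material 4.51 % and open dimer 5.12 %. The dimer figure is probably low, because its opening constant k₂/K, 1.60 min⁻¹, stands close to k, 1.32 min⁻¹. With dissolved ring near 0.46 mM, side product takes a share 6.69 %, so I commit to ring 84.3 %.

In elm, k rises to 7.96 min⁻¹ and K falls to 163 L mol⁻¹. The drain time becomes 0.642 min. With k₄ at 3.22 L mol⁻¹ s⁻¹, ring comes to 97.8 %.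

The forecast gives ring at 85 % in alder and ring at 96 % in elm, starting from “Dimerisation equilibrates within seconds”; my elm figure stands higher.

The simulation gives ring at 81.1 % in alder and ring at 96.5 % in elm. Alder ends with open dimer 8.33 % against my 5.12 %. Elm's drain time lies inside 3.00 min, and at that reading elm holds starting material 0 % and open dimer 0 %.

Alder read at 1.5 min stands early in its drain time. One round of the rule gives F/B = 0.809, so open dimer 53.7 % and free starting material 14.6 %. The simulation gives open dimer as the largest holder at 52.9 %, with starting material 13.1 %.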